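## Structural features

The target is a melampolide-type germacranolide: a ten-membered carbocycle (C1–C10) fused through C6 and C7 to an α-methylene-γ-butyrolactone (O–C6, C7–C11(=C13)–C12) with a trans ring junction. The carbocycle carries a trans-4,5-epoxide (C4 also bears the C15 methyl) and a ring-cis C1=C10 double bond conjugated to the C14 methyl ester (E by the sequence rule, because C14 outranks C9). Two different esters sit on neighbouring carbons: the (2S,3R)-3-chloro-2-hydroxy-2-methylbutanoate on O8 and an acetate on O9. Six contiguous stereocentres run from C4 to C9 (4R,5R,6S,7R,8R,9S), and two more stand next to each other in the side chain. The fragile groups are the α-methylene lactone (a Michael acceptor that rules out later enolate or reducing chemistry), the epoxide (acid), the chlorohydrin (base closes it to an epoxide), the vicinal esters (acyl migration, and migration of the lactone from O6 to a free O8) and the geometry of the C1=C10 unit. The real difficulty is to close the medium ring while setting C6–C9 and then to tell O8 from O9. The key step exploits the fact that C8 and C9 are adjacent, both oxygen-bearing and erythro to each other. Each can therefore come from an aldehyde carbon, so one reductive coupling can form the C8–C9 bond, both hydroxyls and the ten-membered ring, with the C1=C10 alkene making C9 the more easily reduced aldehyde.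

## Logic of the disconnections

39 to 38: the C4–O and C5–O bonds of the epoxide are cut. The epoxide is the most acid-sensitive group, and in 38 the C4=C5 alkene is the only one not conjugated to a carbonyl, so it can be oxidised selectively at the end. Two stereocentres disappear and every earlier step is freed from the epoxide. The forward step must deliver oxygen to the outer face of the E-alkene that gives 4R,5R.

38 to 32 and 36, then 32 to 31: the O8–acyl bond and then the O9–acetyl bond are cut. Esters cannot survive the enolate chemistry needed at C11, and the two side-chain stereocentres can be made on a separate small fragment. The gain is convergence and a simple diol 31. The forward steps demand that O9 is acetylated before O8, and that the hindered O8 accepts an α,α-disubstituted hydroxy acid without acetyl migration and without closing the chlorohydrin.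

36 to 35 to 34 to 33: the C3–Cl bond and then the epoxide are cut. The anti relationship of hydroxyl and chlorine in 36 is that of a trans-epoxide opened at C3 with inversion, and the epoxide is the product of a reagent-controlled epoxidation of an E-allylic alcohol. Both stereocentres then come from one catalytic step. Chloride must attack C3 and not C2, and the L-(+)-tartrate must be used.

31 back to 23 (through 30, 29, 27 and 26): the C14–O oxidation-level changes, the C11=C13 bond and the acetonide are removed. C14 must stay below the ester level during ring closure, because an ester on C10 would turn C1=C10 into a doubly activated alkene that is reduced at C1. The lactone methylenation needs an enolate, so it has to come before any ester is installed and while the diol is masked. The gain is a precursor without C13 and without acyl groups. The acetonide must form on the erythro diol and come off again without the lactone moving to O8.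

23 and 22 to 21: the C8–C9 bond is cut (key step). Both carbons are carbonyl-derived and of like polarity, so a ketyl coupling joins them. One bond, the ring and two stereocentres are traded for an acyclic dialdehyde whose only stereocentres are C6 and C7. The forward step must close a ten-membered ring against intermolecular coupling, let C7 control C8 and the metal control C9, and keep the Z-enal geometry.

21 to 20 to 19 to 18: only functional groups change. The dialdehyde is labile (an epimerisable β-acyloxy aldehyde and a Z-enal), so both aldehydes are released together in the last step from a diol, O9 is uncovered from its PMB ether, and C8 comes from the imide carbonyl. The imide must be reduced without touching the lactone.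

18 to 16 and 12: the C6–C7 bond and the lactone C12–O6 bond are cut (auxiliary-controlled syn aldol followed by lactonisation). Two stereocentres and the lactone come from an achiral enal and a four-carbon imide. The forward step needs the (S)-auxiliary and a boron Z-enolate; the syn adduct closes to the trans lactone.

12 back to 8 (through 11, 10 and 9), then 8 to 4 and 7: protecting-group and oxidation-level changes, then the C1=C10 bond. The olefination puts the ester trans to the chain; that carbon becomes C14, and the ether-bearing carbon cis to the chain becomes C9. The labile Z-enal of 21 then arises by oxidation only, without any isomerisation-prone olefination. The step must be E-selective, and three primary allylic oxygens need masks that come off in sequence (TBS on O6, PMB on O9, TBDPS on O14).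

4 to 2 to 1, 7 to 5 and 6, 16 to 13 and 14: the distal alkene is cleaved, an O–C bond is cut (oxa-Michael addition) and an N-acyl bond is cut. These end at bought materials. The only demand is selective cleavage of the more electron-rich alkene of 2.

## Other disconnections considered

Alternative 1: the cut is C2–C3, paired with re-forming C5–C10, i.e. a [3,3] retron. In the forward sense the potassium alkoxide of the trans-dialkenylcyclohexanol A1 (KH, 18-crown-6) would undergo an anionic oxy-Cope shift to the ten-membered C10 ketone A2.
- In its favour: the ring is made by a unimolecular ring expansion, so no high dilution is needed and there is no entropic penalty. On this point it is better than the closure of 21. The E C4=C5 geometry follows from a chair transition state, which is equal to the chosen plan, where it is bought with 1. C6–C9 are set on a cyclohexane, where relative control is routine; this is better than setting C8 and C9 during a macrocyclisation. The pericyclic mechanism is also more predictable than a ketyl coupling.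
- Against it here: A1 needs six contiguous stereocentres on one ring, including the quaternary carbinol C10. A2 lacks C14 and the C1=C10 alkene, so the ketone would have to be enolised toward C1 and not toward the oxygenated C9 and then carbonylated, with the ring-cis geometry left to the ring. The enolate formed under KH lies β to O8 after proton transfer and could eliminate. The lactone would also still have to be oxidised up from the two silyl ethers.
- Overall: stronger on ring formation and stereocontrol, weaker on functional-group match, and judged longer in total.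

Alternative 2: the cut is the C1=C10 double bond. The phosphonate anion of the open-chain aldehyde A3 (LiCl, amine base, high dilution) would close to the enoate A4.
- In its favour: C14 is at the ester level from the start, so no oxidation-state adjustment at C14 follows ring closure (better than the chosen plan). The required geometry, ester trans to C2, is the normal preference of a trisubstituted Horner–Wadsworth–Emmons reaction, whereas the chosen plan must carry a less stable Z-enal (better). The epoxide can be set early by reagent control on an acyclic allylic alcohol (better than a late substrate-controlled epoxidation). O8 and O9 are told apart by protecting groups from the outset (better).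
- Against it here: a ten-membered ring would be closed by a hindered, fully substituted carbanion that carries a β-silyloxy group. The elimination question is the one the chosen route faces in step 4, but with a better leaving group. Cyclic dimers are a real competitor. A3 is a long linear chain with six stereocentres and an epoxide. The lactone and all the esters still have to be made after ring closure.
- Overall: equal or better in the endgame, clearly weaker in the length and fragility of the precursor and in the ring closure itself.

Alternative 3: the cut is C9–C10. CrCl2 with catalytic NiCl2 would turn the alkenyl iodide of A5 into an alkenylchromium species that adds to the C9 aldehyde and gives the carbinol A6.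
- In its favour: the conditions tolerate epoxide, lactone and α-methylene groups. The alkene geometry is carried over from the iodide with retention, which is better than a ketyl that may rotate. Only C9 is created, one stereocentre instead of two (better). O8 is already masked differently from O9 (better). A6 is closer to 39 than 22 is, so the endgame is shorter (better).
- Against it here: A5 has to carry every sensitive group (epoxide, α-methylene lactone, an epimerisable α-silyloxy aldehyde) through a long linear sequence before the ring exists. It needs a stereodefined trisubstituted alkenyl iodide, a problem of the same class as the Z-enal (equal). The C9 configuration of a macrocyclic addition depends on conformation, as in the chosen plan (equal). A large excess of toxic divalent chromium is needed, against stoichiometric but more benign divalent samarium (chosen plan better). C14 still has to be oxidised (equal).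
- Overall: the strongest of the three. The chosen plan is preferred for its very simple precursor and because C8 and C9 arise together, at the price of the O8/O9 differentiation.

Key step: step 14

Remark on numbering: germacranolide numbering is used throughout (ring C1–C10, lactone carbons C11–C13, C14 on C10, C15 on C4).

Remark on the structures: checked against 39, dialdehyde 21 and diol 22 need no stereochemical correction. "Cis-diol" means the erythro arrangement (8R,9S in 22). Changes of R/S at C6 and C7 along the route reflect changed CIP priorities only, never an inversion.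

Remark on the precursor design: O9 carries the PMB ether (it arrives with the olefination reagent and is removed under neutral conditions just before the oxidation) and O14 the TBDPS ether. C14 is kept at the alcohol level during the coupling. Both aldehydes are released in one oxidation and used at once.

Assumption: 5, 6, 13, 14 and 33 are bought.

Step 1
Reactants: 1 geraniol
Product: 2 geranyl tert-butyldimethylsilyl ether
Conditions: TBSCl, imidazole, CH2Cl2, 0 °C to rt
Reagents that add atoms: tert-butyldimethylsilyl chloride, C[Si](C)(Cl)C(C)(C)C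
Why: Standard silylation of a primary alcohol; TBS is the most labile of the three oxygen masks and can later be taken off O6 alone.

Step 2
Reactants: 2 geranyl tert-butyldimethylsilyl ether
Product: 4 (4E)-6-(tert-butyldimethylsilyloxy)-4-methylhex-4-enal, via epoxide 3 (not isolated)
Conditions: mCPBA, NaHCO3, CH2Cl2, −20 °C; then H5IO6, THF/Et2O, 0 °C
Reagents that add atoms: 3-chloroperoxybenzoic acid, O=C(OO)c1cccc(Cl)c1
Why: Prilezhaev epoxidation should pick the distal trisubstituted alkene, because the other one is deactivated by the allylic oxygen; periodic acid then hydrates the epoxide and cleaves the glycol (Malaprade cleavage), releasing C1 as the aldehyde and acetone.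

Step 3
Reactants: 5 4-methoxybenzyl alcohol, 6 trimethyl 2-phosphonoacrylate
Product: 7 methyl 2-(dimethoxyphosphoryl)-3-(4-methoxybenzyloxy)propanoate
Conditions: NaH (10 mol %), THF, 0 °C
Reagents that add atoms: none
Why: Base-catalysed oxa-Michael addition to a doubly activated acrylate; the stabilised carbanion is protonated by more alcohol, so a catalytic amount of alkoxide suffices.

Step 4
Reactants: 4 (4E)-6-(tert-butyldimethylsilyloxy)-4-methylhex-4-enal, 7 methyl 2-(dimethoxyphosphoryl)-3-(4-methoxybenzyloxy)propanoate
Product: 8 methyl (2E,6E)-8-(tert-butyldimethylsilyloxy)-2-[(4-methoxybenzyloxy)methyl]-6-methylocta-2,6-dienoate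
Conditions: LiCl, DBU, MeCN, 0 °C to rt
Reagents that add atoms: none
Why: Horner–Wadsworth–Emmons olefination under Masamune–Roush conditions; reversible addition should favour the alkene with the ester trans to the chain, so the ester carbon becomes C14 and the ether-bearing carbon cis to the chain becomes C9. Loss of alkoxide from the stabilised β-alkoxy carbanion is the reverse of step 3 and should be uphill.

Step 5
Reactants: 8 methyl (2E,6E)-8-(tert-butyldimethylsilyloxy)-2-[(4-methoxybenzyloxy)methyl]-6-methylocta-2,6-dienoate
Product: 9 (2Z,6E)-8-(tert-butyldimethylsilyloxy)-2-[(4-methoxybenzyloxy)methyl]-6-methylocta-2,6-dien-1-ol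
Conditions: i-Bu2AlH, CH2Cl2, −78 °C; aqueous potassium sodium tartrate
Reagents that add atoms: none
Why: 1,2-Reduction of a conjugated ester to the allylic alcohol by an aluminium hydride; the alkene geometry is untouched (the Z label reflects changed priorities only).

Step 6
Reactants: 9 (2Z,6E)-8-(tert-butyldimethylsilyloxy)-2-[(4-methoxybenzyloxy)methyl]-6-methylocta-2,6-dien-1-ol
Product: 10 (2E,6E)-8-(tert-butyldimethylsilyloxy)-1-(tert-butyldiphenylsilyloxy)-2-[(4-methoxybenzyloxy)methyl]-6-methylocta-2,6-diene
Conditions: TBDPSCl, imidazole, DMF, rt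
Reagents that add atoms: tert-butyldiphenylsilyl chloride, CC(C)(C)[Si](Cl)(c1ccccc1)c1ccccc1
Why: Silylation of the primary allylic alcohol; the TBDPS ether on O14 should survive acid methanolysis, DDQ, SmI2 and amide bases and leave with fluoride late in the route.

Step 7
Reactants: 10 (2E,6E)-8-(tert-butyldimethylsilyloxy)-1-(tert-butyldiphenylsilyloxy)-2-[(4-methoxybenzyloxy)methyl]-6-methylocta-2,6-diene
Product: 11 (2E,6E)-8-(tert-butyldiphenylsilyloxy)-7-[(4-methoxybenzyloxy)methyl]-3-methylocta-2,6-dien-1-ol
Conditions: PPTS, MeOH, rt
Reagents that add atoms: none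
Why: Acid-catalysed methanolysis removes a primary TBS ether far faster than a TBDPS ether; the PMB ether is inert to these conditions.

Step 8
Reactants: 11 (2E,6E)-8-(tert-butyldiphenylsilyloxy)-7-[(4-methoxybenzyloxy)methyl]-3-methylocta-2,6-dien-1-ol
Product: 12 (2E,6E)-8-(tert-butyldiphenylsilyloxy)-7-[(4-methoxybenzyloxy)methyl]-3-methylocta-2,6-dienal
Conditions: MnO2, CH2Cl2, rt
Reagents that add atoms: none
Why: Allylic oxidation with MnO2 gives the geranial-type E-enal (C6) without isomerisation or over-oxidation.

Step 9
Reactants: 13 monomethyl succinate, 14 (S)-4-benzyl-1,3-oxazolidin-2-one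
Product: 16 methyl 4-[(4S)-4-benzyl-2-oxo-1,3-oxazolidin-3-yl]-4-oxobutanoate, via mixed anhydride 15 (not isolated)
Conditions: pivaloyl chloride, Et3N, THF, −20 °C; then 14, LiCl, rt
Reagents that add atoms: none
Why: N-Acylation of the auxiliary through the pivalic mixed anhydride; the hindered pivaloyl carbonyl directs attack to the succinyl carbonyl.

Step 10
Reactants: 16 methyl 4-[(4S)-4-benzyl-2-oxo-1,3-oxazolidin-3-yl]-4-oxobutanoate, 12 (2E,6E)-8-(tert-butyldiphenylsilyloxy)-7-[(4-methoxybenzyloxy)methyl]-3-methylocta-2,6-dienal
Product: 18 (4S)-4-benzyl-3-[(2R,3S)-2-{(1E,5E)-7-(tert-butyldiphenylsilyloxy)-6-[(4-methoxybenzyloxy)methyl]-2-methylhepta-1,5-dienyl}-5-oxooxolane-3-carbonyl]-1,3-oxazolidin-2-one, via aldol adduct 17 (not isolated)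
Conditions: Bu2BOTf, iPr2NEt, CH2Cl2, −78 to 0 °C; 12, −78 to 0 °C; pH 7 buffer, MeOH, H2O2, 0 °C; then PhMe, 40 °C
Reagents that add atoms: none
Why: Evans syn aldol: the boron Z-enolate of the imide (not of the ester) reacts through a Zimmerman–Traxler chair on the face away from the benzyl group, which sets C7 and C6 in the syn arrangement required. The γ-hydroxy ester then closes onto C12 with loss of methanol, and a syn adduct necessarily gives the trans-4,5-disubstituted lactone.

Step 11
Reactants: 18 (4S)-4-benzyl-3-[(2R,3S)-2-{(1E,5E)-7-(tert-butyldiphenylsilyloxy)-6-[(4-methoxybenzyloxy)methyl]-2-methylhepta-1,5-dienyl}-5-oxooxolane-3-carbonyl]-1,3-oxazolidin-2-one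
Product: 19 (4R,5R)-5-{(1E,5E)-7-(tert-butyldiphenylsilyloxy)-6-[(4-methoxybenzyloxy)methyl]-2-methylhepta-1,5-dienyl}-4-(hydroxymethyl)oxolan-2-one
Conditions: NaBH4, THF/H2O, 0 °C to rt
Reagents that add atoms: none
Why: Reductive removal of the auxiliary: borohydride attacks the activated exocyclic imide carbonyl much faster than the γ-lactone, giving the C8 alcohol and releasing 14 for reuse. The more substituted 6,12-lactone is expected to be the thermodynamically preferred one should any acyl transfer to O8 occur.

Step 12
Reactants: 19 (4R,5R)-5-{(1E,5E)-7-(tert-butyldiphenylsilyloxy)-6-[(4-methoxybenzyloxy)methyl]-2-methylhepta-1,5-dienyl}-4-(hydroxymethyl)oxolan-2-one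
Product: 20 (4R,5R)-5-{(1E,5E)-6-[(tert-butyldiphenylsilyloxy)methyl]-7-hydroxy-2-methylhepta-1,5-dienyl}-4-(hydroxymethyl)oxolan-2-one
Conditions: DDQ, CH2Cl2/pH 7 buffer, 0 °C
Reagents that add atoms: none
Why: Oxidative cleavage of the PMB ether under neutral conditions uncovers O9 without touching the silyl ether, the lactone or the alkenes.

Step 13
Reactants: 20 (4R,5R)-5-{(1E,5E)-6-[(tert-butyldiphenylsilyloxy)methyl]-7-hydroxy-2-methylhepta-1,5-dienyl}-4-(hydroxymethyl)oxolan-2-one
Product: 21 (2R,3S)-2-{(1E,5Z)-6-[(tert-butyldiphenylsilyloxy)methyl]-2-methyl-7-oxohepta-1,5-dienyl}-5-oxooxolane-3-carbaldehyde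
Conditions: Dess–Martin periodinane, NaHCO3, CH2Cl2, 0 °C; used at once
Reagents that add atoms: none
Why: Buffered Dess–Martin oxidation converts both primary alcohols in one operation; the near-neutral medium should spare the Z-enal geometry and avoid epimerisation or β-elimination at C7.

Step 14
Reactants: 21 (2R,3S)-2-{(1E,5Z)-6-[(tert-butyldiphenylsilyloxy)methyl]-2-methyl-7-oxohepta-1,5-dienyl}-5-oxooxolane-3-carbaldehyde
Product: 22 (1(10)Z,4E,6R,7R,8R,9S)-14-(tert-butyldiphenylsilyloxy)-8,9-dihydroxygermacra-1(10),4-dien-12,6-olide
Conditions: SmI2 (4 equiv), THF, −78 to 0 °C, 21 added over 8 h (final 2 mM); aqueous NH4Cl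
Reagents that add atoms: none
Why: SmI2 gives one electron to the conjugated C9 aldehyde, the easier one to reduce; the trivalent-samarium ketyl, an oxygen-substituted allyl radical, adds through C9 to the C8 aldehyde held on the same oxophilic metal, and a second electron gives the samarium diolate that is protonated on work-up. The closest known reaction type is the SmI2-mediated intramolecular pinacol coupling of dialdehydes to cyclic cis-diols. The ten-membered ring closes in a 10-exo-trig mode (attack at the carbonyl carbon, oxygen left outside the ring), helped by high dilution and by the two trisubstituted alkenes and the trans-lactone, which take five rotors out of the chain. C8 is controlled by C7: the new bond should form anti to the C7–C6 bond (Felkin-type, C6 being the larger, oxygen-bearing branch), which gives the 7,8-syn relationship. C9 is controlled relative to C8 by the metal: with both oxygens on one samarium the O–C8–C9–O torsion is small, and with C7 and C10 held gauche by the short Z-C1=C10 bridge the erythro (ring-cis) diol should result. The step needs coupling at the carbonyl carbon and not at C1, retention of the Z geometry in the ketyl, and no reduction of the lactone or of the allylic C14–O bond. The substituent on C10 shields C1, cyclisation at low temperature without HMPA or a proton source should outrun bond rotation and over-reduction, and unactivated lactones and silyl ethers are inert to SmI2 in THF.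

Step 15
Reactants: 22 (1(10)Z,4E,6R,7R,8R,9S)-14-(tert-butyldiphenylsilyloxy)-8,9-dihydroxygermacra-1(10),4-dien-12,6-olide
Product: 23 (1(10)Z,4E,6R,7S,8R,9S)-14-(tert-butyldiphenylsilyloxy)-8,9-(isopropylidenedioxy)germacra-1(10),4-dien-12,6-olide
Conditions: 2,2-dimethoxypropane, PPTS, CH2Cl2, rt
Reagents that add atoms: 2,2-dimethoxypropane, COC(C)(C)OC
Why: Acetonide formation by transketalisation; the erythro diol can bring both oxygens syn-clinal, and the ketal blocks O8 from attacking the lactone during the base step that follows.

Step 16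
Reactants: 23 (1(10)Z,4E,6R,7S,8R,9S)-14-(tert-butyldiphenylsilyloxy)-8,9-(isopropylidenedioxy)germacra-1(10),4-dien-12,6-olide
Product: 26 (1(10)Z,4E,6R,7S,8R,9S)-14-(tert-butyldiphenylsilyloxy)-8,9-(isopropylidenedioxy)germacra-1(10),4,11(13)-trien-12,6-olide, via Mannich base 24 (not isolated), via ammonium iodide 25 (not isolated)
Conditions: LiN(iPr)2, THF, −78 °C; Me2N=CH2+ I−, −78 to 0 °C; then MeI, MeOH, rt; then aqueous NaHCO3, CH2Cl2, rt
Reagents that add atoms: N,N-dimethylmethyleneiminium iodide, C=[N+](C)C.[I-]
Why: α-Methylenation of a lactone by the Eschenmoser-salt sequence: Mannich alkylation of the lithium enolate at C11, N-methylation and Hofmann-type elimination of trimethylamine. No ester is present yet and the enolate has no β-leaving group; the C11 configuration of 24 is irrelevant.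

Step 17
Reactants: 26 (1(10)Z,4E,6R,7S,8R,9S)-14-(tert-butyldiphenylsilyloxy)-8,9-(isopropylidenedioxy)germacra-1(10),4,11(13)-trien-12,6-olide
Product: 27 (1(10)Z,4E,6R,7S,8R,9S)-14-hydroxy-8,9-(isopropylidenedioxy)germacra-1(10),4,11(13)-trien-12,6-olide
Conditions: HF·pyridine, pyridine, THF, 0 °C to rt
Reagents that add atoms: none
Why: Fluoride cleavage of the primary silyl ether; buffering with pyridine keeps the acetonide and the methylene lactone intact.

Step 18
Reactants: 27 (1(10)Z,4E,6R,7S,8R,9S)-14-hydroxy-8,9-(isopropylidenedioxy)germacra-1(10),4,11(13)-trien-12,6-olide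
Product: 29 (1(10)E,4E,6R,7S,8R,9S)-8,9-(isopropylidenedioxy)germacra-1(10),4,11(13)-trien-12,6-olid-14-oic acid, via enal 28 (not isolated)
Conditions: Dess–Martin periodinane, NaHCO3, CH2Cl2, rt; then NaClO2, NaH2PO4, 2-methylbut-2-ene, t-BuOH/H2O, 0 °C
Reagents that add atoms: sodium chlorite, [Na+].[O-]Cl=O
Why: Dess–Martin oxidation followed by Pinnick oxidation of the crude enal; this enal has its carbonyl trans to the chain, the stable geometry. The scavenger removes hypochlorite, so neither the C4=C5 alkene nor the methylene lactone is attacked.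

Step 19
Reactants: 29 (1(10)E,4E,6R,7S,8R,9S)-8,9-(isopropylidenedioxy)germacra-1(10),4,11(13)-trien-12,6-olid-14-oic acid
Product: 30 methyl (1(10)E,4E,6R,7S,8R,9S)-8,9-(isopropylidenedioxy)germacra-1(10),4,11(13)-trien-12,6-olid-14-oate
Conditions: MeI, KHCO3, DMF, rt
Reagents that add atoms: iodomethane, CI
Why: O-Alkylation of the carboxylate under weakly basic conditions; a diazoalkane is avoided because it would add to the methylene lactone as a dipole.

Step 20
Reactants: 30 methyl (1(10)E,4E,6R,7S,8R,9S)-8,9-(isopropylidenedioxy)germacra-1(10),4,11(13)-trien-12,6-olid-14-oate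
Product: 31 methyl (1(10)E,4E,6R,7R,8R,9S)-8,9-dihydroxygermacra-1(10),4,11(13)-trien-12,6-olid-14-oate
Conditions: AcOH/H2O (4:1), 40 °C
Reagents that add atoms: none
Why: Mild acid hydrolysis of the ketal; the weak acid and moderate temperature are chosen to keep the lactone on O6 and to avoid transannular reactions of the diene.

Step 21
Reactants: 31 methyl (1(10)E,4E,6R,7R,8R,9S)-8,9-dihydroxygermacra-1(10),4,11(13)-trien-12,6-olid-14-oate
Product: 32 methyl (1(10)E,4E,6R,7R,8R,9S)-9-acetoxy-8-hydroxygermacra-1(10),4,11(13)-trien-12,6-olid-14-oate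
Conditions: Ac2O (1.05 equiv), 2,4,6-collidine, CH2Cl2, −40 to 0 °C
Reagents that add atoms: acetic anhydride, CC(=O)OC(C)=O
Why: Site-selective acylation: O9 is flanked by the planar C10 and should be the more exposed hydroxyl, whereas O8 lies next to the ring-fusion carbon C7 under the lactone. One equivalent of anhydride with a weak hindered base at low temperature should acetylate O9 first and keep acetyl migration slow.

Step 22
Reactants: 33 (E)-2-methylbut-2-en-1-ol
Product: 34 (2S,3S)-2,3-epoxy-2-methylbutan-1-ol
Conditions: Ti(OiPr)4 (cat.), L-(+)-diisopropyl tartrate, t-BuOOH, 4 Å sieves, CH2Cl2, −20 °C; non-aqueous work-up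
Reagents that add atoms: tert-butyl hydroperoxide, CC(C)(C)OO
Why: Sharpless asymmetric epoxidation; with the L-(+)-tartrate the oxygen is delivered to the face that gives the 2S,3S epoxy alcohol, as for other E-allylic alcohols, and both side-chain stereocentres are set here.

Step 23
Reactants: 34 (2S,3S)-2,3-epoxy-2-methylbutan-1-ol
Product: 35 (2R,3S)-2,3-epoxy-2-methylbutanoic acid
Conditions: RuCl3 (cat.), NaIO4, EtOAc/MeCN/H2O, rt
Reagents that add atoms: water, O
Why: Ruthenium tetroxide oxidation of a primary alcohol to the acid, a standard way to glycidic acids; the epoxide is untouched and the descriptor at C2 changes only because the priorities change.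

Step 24
Reactants: 35 (2R,3S)-2,3-epoxy-2-methylbutanoic acid
Product: 36 (2S,3R)-3-chloro-2-hydroxy-2-methylbutanoic acid
Conditions: HCl (2 M in Et2O), 0 °C
Reagents that add atoms: hydrogen chloride, Cl
Why: Acid-mediated opening of a glycidic acid by chloride: attack at C2 is disfavoured by the adjacent carboxyl and by its tertiary nature, so chloride should enter at C3 with inversion, which gives the anti chlorohydrin with C2 unchanged.

Step 25
Reactants: 32 methyl (1(10)E,4E,6R,7R,8R,9S)-9-acetoxy-8-hydroxygermacra-1(10),4,11(13)-trien-12,6-olid-14-oate, 36 (2S,3R)-3-chloro-2-hydroxy-2-methylbutanoic acid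
Product: 38 methyl (1(10)E,4E,6R,7S,8R,9S)-9-acetoxy-8-[(2S,3R)-3-chloro-2-hydroxy-2-methylbutanoyloxy]germacra-1(10),4,11(13)-trien-12,6-olid-14-oate, via mixed anhydride 37 (not isolated)
Conditions: 2,4,6-trichlorobenzoyl chloride, Et3N, THF, 0 °C; then 32, DMAP, PhMe, rt
Reagents that add atoms: none
Why: Yamaguchi esterification: the mixed anhydride is attacked by DMAP at the aliphatic carbonyl and the acylpyridinium acylates O8. The tertiary hydroxyl of the acid is too hindered to compete, and amine bases are too weak to close the chlorohydrin.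

Step 26
Reactants: 38 methyl (1(10)E,4E,6R,7S,8R,9S)-9-acetoxy-8-[(2S,3R)-3-chloro-2-hydroxy-2-methylbutanoyloxy]germacra-1(10),4,11(13)-trien-12,6-olid-14-oate
Product: 39 methyl (1(10)E,4R,5R,6S,7R,8R,9S)-9-acetoxy-8-[(2S,3R)-3-chloro-2-hydroxy-2-methylbutanoyloxy]-4,5-epoxygermacra-1(10),11(13)-dien-12,6-olid-14-oate
Conditions: mCPBA, NaHCO3, CH2Cl2, 0 °C
Reagents that add atoms: 3-chloroperoxybenzoic acid, O=C(OO)c1cccc(Cl)c1
Why: Prilezhaev epoxidation: C4=C5 is the only alkene not conjugated to a carbonyl, so it should react alone. The peracid can reach only the outer face of the E-alkene in the ten-membered ring, and the conformer fixed by the trans-lactone is expected to expose the face that gives 4R,5R; syn addition keeps C3 and C6 trans.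

Compound list

1 | geraniol, (2E)-3,7-dimethylocta-2,6-dien-1-ol | CC(C)=CCC/C(C)=C/CO | starting material
2 | geranyl tert-butyldimethylsilyl ether | CC(C)=CCC/C(C)=C/CO[Si](C)(C)C(C)(C)C | intermediate
3 | 6,7-epoxide of 2 (racemic), tert-butyl{[(2E)-5-(3,3-dimethyloxiran-2-yl)-3-methylpent-2-en-1-yl]oxy}dimethylsilane | CC1(C)OC1CC/C(C)=C/CO[Si](C)(C)C(C)(C)C | intermediate (not isolated)
4 | (4E)-6-(tert-butyldimethylsilyloxy)-4-methylhex-4-enal | O=CCC/C(C)=C/CO[Si](C)(C)C(C)(C)C | intermediate
5 | 4-methoxybenzyl alcohol | COc1ccc(CO)cc1 | starting material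
6 | trimethyl 2-phosphonoacrylate, methyl 2-(dimethoxyphosphoryl)prop-2-enoate | C=C(C(=O)OC)P(=O)(OC)OC | starting material
7 | methyl 2-(dimethoxyphosphoryl)-3-(4-methoxybenzyloxy)propanoate (racemic) | COC(=O)C(COCc1ccc(OC)cc1)P(=O)(OC)OC | intermediate
8 | methyl (2E,6E)-8-(tert-butyldimethylsilyloxy)-2-[(4-methoxybenzyloxy)methyl]-6-methylocta-2,6-dienoate (ester trans to the chain) | COC(=O)/C(COCc1ccc(OC)cc1)=C/CC/C(C)=C/CO[Si](C)(C)C(C)(C)C | intermediate
9 | (2Z,6E)-8-(tert-butyldimethylsilyloxy)-2-[(4-methoxybenzyloxy)methyl]-6-methylocta-2,6-dien-1-ol | OC/C(COCc1ccc(OC)cc1)=C/CC/C(C)=C/CO[Si](C)(C)C(C)(C)C | intermediate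
10 | (2E,6E)-8-(tert-butyldimethylsilyloxy)-1-(tert-butyldiphenylsilyloxy)-2-[(4-methoxybenzyloxy)methyl]-6-methylocta-2,6-diene | CC(C)(C)[Si](OC/C(COCc1ccc(OC)cc1)=C/CC/C(C)=C/CO[Si](C)(C)C(C)(C)C)(c1ccccc1)c1ccccc1 | intermediate
11 | (2E,6E)-8-(tert-butyldiphenylsilyloxy)-7-[(4-methoxybenzyloxy)methyl]-3-methylocta-2,6-dien-1-ol | OC/C=C(\C)CC/C=C(/CO[Si](c1ccccc1)(c1ccccc1)C(C)(C)C)COCc1ccc(OC)cc1 | intermediate
12 | (2E,6E)-8-(tert-butyldiphenylsilyloxy)-7-[(4-methoxybenzyloxy)methyl]-3-methylocta-2,6-dienal | O=C/C=C(\C)CC/C=C(/CO[Si](c1ccccc1)(c1ccccc1)C(C)(C)C)COCc1ccc(OC)cc1 | intermediate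
13 | monomethyl succinate, 4-methoxy-4-oxobutanoic acid | COC(=O)CCC(=O)O | starting material
14 | (S)-4-benzyl-1,3-oxazolidin-2-one | O=C1OC[C@H](Cc2ccccc2)N1 | starting material
15 | 4-methoxy-4-oxobutanoic pivalic anhydride | COC(=O)CCC(=O)OC(=O)C(C)(C)C | intermediate (not isolated)
16 | methyl 4-[(4S)-4-benzyl-2-oxo-1,3-oxazolidin-3-yl]-4-oxobutanoate | COC(=O)CCC(=O)N1[C@@H](Cc2ccccc2)COC1=O | intermediate
17 | syn-aldol adduct, methyl (3S,4R,5E,9E)-3-{[(4S)-4-benzyl-2-oxo-1,3-oxazolidin-3-yl]carbonyl}-11-(tert-butyldiphenylsilyloxy)-4-hydroxy-10-[(4-methoxybenzyloxy)methyl]-6-methylundeca-5,9-dienoate | COC(=O)C[C@@H]([C@H](O)/C=C(\C)CC/C=C(/CO[Si](c1ccccc1)(c1ccccc1)C(C)(C)C)COCc1ccc(OC)cc1)C(=O)N1[C@@H](Cc2ccccc2)COC1=O | intermediate (not isolated)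
18 | trans-lactone imide, (4S)-4-benzyl-3-[(2R,3S)-2-{(1E,5E)-7-(tert-butyldiphenylsilyloxy)-6-[(4-methoxybenzyloxy)methyl]-2-methylhepta-1,5-dienyl}-5-oxooxolane-3-carbonyl]-1,3-oxazolidin-2-one | O=C([C@H]1CC(=O)O[C@@H]1/C=C(\C)CC/C=C(/CO[Si](c1ccccc1)(c1ccccc1)C(C)(C)C)COCc1ccc(OC)cc1)N1[C@@H](Cc2ccccc2)COC1=O | intermediate
19 | (4R,5R)-5-{(1E,5E)-7-(tert-butyldiphenylsilyloxy)-6-[(4-methoxybenzyloxy)methyl]-2-methylhepta-1,5-dienyl}-4-(hydroxymethyl)oxolan-2-one (trans) | OC[C@H]1CC(=O)O[C@@H]1/C=C(\C)CC/C=C(/CO[Si](c1ccccc1)(c1ccccc1)C(C)(C)C)COCc1ccc(OC)cc1 | intermediate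
20 | (4R,5R)-5-{(1E,5E)-6-[(tert-butyldiphenylsilyloxy)methyl]-7-hydroxy-2-methylhepta-1,5-dienyl}-4-(hydroxymethyl)oxolan-2-one (C9 hydroxymethyl cis to the chain) | OC[C@H]1CC(=O)O[C@@H]1/C=C(\C)CC/C=C(/CO[Si](c1ccccc1)(c1ccccc1)C(C)(C)C)CO | intermediate
21 | trans-lactone dialdehyde, (2R,3S)-2-{(1E,5Z)-6-[(tert-butyldiphenylsilyloxy)methyl]-2-methyl-7-oxohepta-1,5-dienyl}-5-oxooxolane-3-carbaldehyde | O=C[C@H]1CC(=O)O[C@@H]1/C=C(\C)CC/C=C(/CO[Si](c1ccccc1)(c1ccccc1)C(C)(C)C)C=O | intermediate
22 | (1(10)Z,4E,6R,7R,8R,9S)-14-(tert-butyldiphenylsilyloxy)-8,9-dihydroxygermacra-1(10),4-dien-12,6-olide (trans-lactone, 8,9-erythro) | O=C1C[C@H]2[C@H](O1)/C=C(\C)CC/C=C(/CO[Si](c1ccccc1)(c1ccccc1)C(C)(C)C)[C@H](O)[C@@H]2O | intermediate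
23 | (1(10)Z,4E,6R,7S,8R,9S)-14-(tert-butyldiphenylsilyloxy)-8,9-(isopropylidenedioxy)germacra-1(10),4-dien-12,6-olide | O=C1C[C@H]2[C@H](O1)/C=C(\C)CC/C=C(/CO[Si](c1ccccc1)(c1ccccc1)C(C)(C)C)[C@@H]3OC(C)(C)O[C@@H]32 | intermediate
24 | Mannich base, 23 with a dimethylaminomethyl group on C11 (C11 epimers) | O=C1C(CN(C)C)[C@H]2[C@H](O1)/C=C(\C)CC/C=C(/CO[Si](c1ccccc1)(c1ccccc1)C(C)(C)C)[C@@H]3OC(C)(C)O[C@@H]32 | intermediate (not isolated)
25 | trimethylammonium iodide of 24 | O=C1C(C[N+](C)(C)C)[C@H]2[C@H](O1)/C=C(\C)CC/C=C(/CO[Si](c1ccccc1)(c1ccccc1)C(C)(C)C)[C@@H]3OC(C)(C)O[C@@H]32.[I-] | intermediate (not isolated)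
26 | (1(10)Z,4E,6R,7S,8R,9S)-14-(tert-butyldiphenylsilyloxy)-8,9-(isopropylidenedioxy)germacra-1(10),4,11(13)-trien-12,6-olide | O=C1C(=C)[C@H]2[C@H](O1)/C=C(\C)CC/C=C(/CO[Si](c1ccccc1)(c1ccccc1)C(C)(C)C)[C@@H]3OC(C)(C)O[C@@H]32 | intermediate
27 | (1(10)Z,4E,6R,7S,8R,9S)-14-hydroxy-8,9-(isopropylidenedioxy)germacra-1(10),4,11(13)-trien-12,6-olide | O=C1C(=C)[C@H]2[C@H](O1)/C=C(\C)CC/C=C(/CO)[C@@H]3OC(C)(C)O[C@@H]32 | intermediate
28 | (1(10)E,4E,6R,7S,8R,9S)-8,9-(isopropylidenedioxy)-14-oxogermacra-1(10),4,11(13)-trien-12,6-olide | O=C1C(=C)[C@H]2[C@H](O1)/C=C(\C)CC/C=C(/C=O)[C@@H]3OC(C)(C)O[C@@H]32 | intermediate (not isolated)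
29 | (1(10)E,4E,6R,7S,8R,9S)-8,9-(isopropylidenedioxy)germacra-1(10),4,11(13)-trien-12,6-olid-14-oic acid | O=C1C(=C)[C@H]2[C@H](O1)/C=C(\C)CC/C=C(/C(=O)O)[C@@H]3OC(C)(C)O[C@@H]32 | intermediate
30 | methyl (1(10)E,4E,6R,7S,8R,9S)-8,9-(isopropylidenedioxy)germacra-1(10),4,11(13)-trien-12,6-olid-14-oate | O=C1C(=C)[C@H]2[C@H](O1)/C=C(\C)CC/C=C(/C(=O)OC)[C@@H]3OC(C)(C)O[C@@H]32 | intermediate
31 | methyl (1(10)E,4E,6R,7R,8R,9S)-8,9-dihydroxygermacra-1(10),4,11(13)-trien-12,6-olid-14-oate | O=C1C(=C)[C@H]2[C@H](O1)/C=C(\C)CC/C=C(/C(=O)OC)[C@H](O)[C@@H]2O | intermediate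
32 | methyl (1(10)E,4E,6R,7R,8R,9S)-9-acetoxy-8-hydroxygermacra-1(10),4,11(13)-trien-12,6-olid-14-oate | O=C1C(=C)[C@H]2[C@H](O1)/C=C(\C)CC/C=C(/C(=O)OC)[C@H](OC(C)=O)[C@@H]2O | intermediate
33 | (E)-2-methylbut-2-en-1-ol (tiglyl alcohol, the reduction product of tiglic acid) | C/C=C(\C)CO | starting material
34 | (2S,3S)-2,3-epoxy-2-methylbutan-1-ol | OC[C@]1(C)O[C@H]1C | intermediate
35 | (2R,3S)-2,3-epoxy-2-methylbutanoic acid | OC(=O)[C@]1(C)O[C@H]1C | intermediate
36 | (2S,3R)-3-chloro-2-hydroxy-2-methylbutanoic acid | OC(=O)[C@](C)(O)[C@@H](C)Cl | intermediate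
37 | (2S,3R)-3-chloro-2-hydroxy-2-methylbutanoic 2,4,6-trichlorobenzoic anhydride | O=C(OC(=O)[C@](C)(O)[C@@H](C)Cl)c1c(Cl)cc(Cl)cc1Cl | intermediate (not isolated)
38 | methyl (1(10)E,4E,6R,7S,8R,9S)-9-acetoxy-8-[(2S,3R)-3-chloro-2-hydroxy-2-methylbutanoyloxy]germacra-1(10),4,11(13)-trien-12,6-olid-14-oate | O=C1C(=C)[C@H]2[C@H](O1)/C=C(\C)CC/C=C(/C(=O)OC)[C@H](OC(C)=O)[C@@H]2OC(=O)[C@](C)(O)[C@@H](C)Cl | intermediate
39 | methyl (1(10)E,4R,5R,6S,7R,8R,9S)-9-acetoxy-8-[(2S,3R)-3-chloro-2-hydroxy-2-methylbutanoyloxy]-4,5-epoxygermacra-1(10),11(13)-dien-12,6-olid-14-oate (CNP0185503.3) | C=C1C(=O)O[C@H]2[C@H]1[C@@H](OC(=O)[C@](C)(O)[C@@H](C)Cl)[C@@H](OC(C)=O)/C(C(=O)OC)=C\CC[C@@]1(C)O[C@H]21 | target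

Total step count: 26. Longest linear sequence: 21 steps (steps 1, 2, 4–8, 10–21, 25, 26, from 1 to 39); steps 3, 9 and 22–24 are side branches.

Steps least certain to work

Step 14 (key step). Ring closure has to compete with intermolecular coupling and plain reduction. The harder problem to remove by dilution is incomplete control of the C8–C9 relationship: a ten-membered transition state can also accommodate the threo arrangement, and rotation in the allyl-type ketyl can erode the Z geometry. The fallback changes how C9 is set. It sets out from 21: the coupling is run as before, and the diol fraction, including the C9 epimer of 22 F1, is oxidised with MnO2 at the allylic hydroxyl only to the 8-hydroxy-9-oxo enone F2. Reduction with Zn(BH4)2 goes through a zinc chelate between O8 and the ketone, with hydride delivered anti to C7, and should give the anti (erythro) diol, returning to the route at 22.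

Step 4. The olefination may show poor geometric selectivity, because the substituent on the carbanion carbon is larger than methyl and its ether oxygen can chelate lithium; the carbanion may also partly lose alkoxide by retro-Michael reaction. The fallback sets out from 4: a Morita–Baylis–Hillman reaction with methyl acrylate (DABCO) gives the β-hydroxy α-methylene ester F3. NBS/Me2S converts it with allylic transposition into the thermodynamically controlled allyl bromide F4, with the ester trans to the chain. 4-Methoxybenzyl alcohol with Ag2O then displaces bromide and comes back to the route at 8.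

Step 21. Site selectivity between two secondary hydroxyls may be poor, and the acetyl group may migrate from O9 to O8 under base. The fallback sets out from 31: trimethyl orthoacetate with PPTS gives the cyclic orthoacetate F5, and aqueous acetic acid opens it under stereoelectronic control. This places the acetate on the more hindered oxygen, so it is complementary to direct acylation and covers the case in which O9 proves the less accessible hydroxyl; it returns to the route at 32.

Step 25. Acylation of the hindered O8 by an α,α-disubstituted hydroxy acid may be slow. That would leave time for acetyl migration and for DMAP to attack the wrong carbonyl of the mixed anhydride. The fallback sets out from 32: it is acylated with the smaller, hydroxyl-free acid 35 (as its acid chloride, pyridine, −20 °C) to give the epoxy ester F6. Pyridinium chloride in CH2Cl2 then opens the glycidate at C3 of the side chain with inversion, before the ring epoxide exists, and returns to the route at 38.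

Step 26. Facial selectivity at C4=C5 rests on the ring conformation alone and may be poor. The fallback sets out from 38 and returns at 39 with reagent control instead of substrate control: a Shi epoxidation with the enantiomer of the fructose-derived ketone whose spiro transition state delivers oxygen to the required face (KHSO5, pH 8 buffer, MeCN, 0 °C). It makes no new compound.

## Further compounds

F1 | step 14 | C9 epimer of 22, (1(10)Z,4E)-14-(tert-butyldiphenylsilyloxy)-8,9-dihydroxygermacra-1(10),4-dien-12,6-olide with the threo 8,9-diol | O=C1C[C@H]2[C@H](O1)/C=C(\C)CC/C=C(/CO[Si](c1ccccc1)(c1ccccc1)C(C)(C)C)[C@@H](O)[C@@H]2O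
F2 | step 14 | (1(10)Z,4E)-14-(tert-butyldiphenylsilyloxy)-8-hydroxy-9-oxogermacra-1(10),4-dien-12,6-olide | O=C1C[C@H]2[C@H](O1)/C=C(\C)CC/C=C(/CO[Si](c1ccccc1)(c1ccccc1)C(C)(C)C)C(=O)[C@@H]2O
F3 | step 4 | methyl (6E)-8-(tert-butyldimethylsilyloxy)-3-hydroxy-6-methyl-2-methylideneoct-6-enoate (racemic) | C=C(C(=O)OC)C(O)CC/C(C)=C/CO[Si](C)(C)C(C)(C)C
F4 | step 4 | methyl (2Z,6E)-2-(bromomethyl)-8-(tert-butyldimethylsilyloxy)-6-methylocta-2,6-dienoate | COC(=O)/C(CBr)=C/CC/C(C)=C/CO[Si](C)(C)C(C)(C)C
F5 | step 21 | cyclic 8,9-orthoacetate (2-methoxy-2-methyl-1,3-dioxolane) of 31 | O=C1C(=C)[C@H]2[C@H](O1)/C=C(\C)CC/C=C(/C(=O)OC)[C@@H]3OC(C)(OC)O[C@@H]32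
F6 | step 25 | methyl (1(10)E,4E)-9-acetoxy-8-[(2R,3S)-2,3-epoxy-2-methylbutanoyloxy]germacra-1(10),4,11(13)-trien-12,6-olid-14-oate | O=C1C(=C)[C@H]2[C@H](O1)/C=C(\C)CC/C=C(/C(=O)OC)[C@H](OC(C)=O)[C@@H]2OC(=O)[C@]3(C)O[C@H]3C
F0 | step 26 | none | none
A1 | alternative 1 | trans-2-isopropenyl-1-vinylcyclohexan-1-ol with OTBS on C6, the 3-(TBSO)prop-1-en-2-yl group on C7 and the 8,9-acetonide (oxy-Cope substrate) | C=C[C@@]1(O)[C@H](C(C)=C)[C@@H](O[Si](C)(C)C(C)(C)C)[C@H](C(=C)CO[Si](C)(C)C(C)(C)C)[C@H]2OC(C)(C)O[C@H]21
A2 | alternative 1 | ten-membered C10 ketone with E C4=C5 and C6–C9 in place (oxy-Cope product) | O=C1CCC/C(C)=C/[C@@H](O[Si](C)(C)C(C)(C)C)[C@H](C(=C)CO[Si](C)(C)C(C)(C)C)[C@H]2OC(C)(C)O[C@H]21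
A3 | alternative 2 | open-chain C1 aldehyde with the C10 phosphonoacetate, 4,5-epoxide and protected C6, C8, C9, C12 oxygens (olefination substrate) | O=CCC[C@@]1(C)O[C@@H]1[C@@H](O[Si](C)(C)C(C)(C)C)[C@H](C(=C)CO[Si](C)(C)C(C)(C)C)[C@@H](OCc2ccc(OC)cc2)[C@@H](O[Si](CC)(CC)CC)C(C(=O)OC)P(=O)(OC)OC
A4 | alternative 2 | ten-membered ring-cis C1=C10 enoate with the 4,5-epoxide (olefination product) | C=C(CO[Si](C)(C)C(C)(C)C)[C@H]1[C@H](O[Si](C)(C)C(C)(C)C)[C@H]2O[C@]2(C)CC/C=C(/C(=O)OC)[C@H](O[Si](CC)(CC)CC)[C@@H]1OCc3ccc(OC)cc3
A5 | alternative 3 | open-chain C9 aldehyde with the C10 alkenyl iodide, epoxide and α-methylene lactone (chromium-mediated coupling substrate) | I/C(COCc1ccc(OC)cc1)=C\CC[C@@]2(C)O[C@@H]2[C@H]3OC(=O)C(=C)[C@@H]3[C@@H](O[Si](C)(C)C(C)(C)C)C=O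
A6 | alternative 3 | ten-membered C9 carbinol with epoxide, lactone and ring-cis C1=C10 (coupling product) | C=C1C(=O)O[C@H]2[C@H]1[C@@H](O[Si](C)(C)C(C)(C)C)[C@@H](O)/C(COCc3ccc(OC)cc3)=C\CC[C@@]1(C)O[C@H]21
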